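**Retrosynthetic overview** (labdane numbering C1–C16)

1. The lactone ring is closed last. The C12–C13 bond comes from 1,6-addition of the dianion of the (S)-malic acid dioxolanone 17 to vinyl dienone 15; C13 is set by the acetal centre.
2. Key step: dienone 15 arises from divinyl carbinol 12 by a [3,3]-sigmatropic chromate shift, which makes the C7–O bond and the C8=C9 alkene together.
3. The 6-OH comes from hydride delivery to enedione 9 anti to the C10 methyl; 9 comes from octalone 8 by allylic oxidation.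
4. Octalone 8 comes from (S)-carvone, which is ring B: C10 is built by methylation then allylation anti to the isopropenyl group, and ring A by cation–olefin closure of the isopropenyl cation onto the allyl group.
5. Ring order: ring B (bought) → ring A (step 3) → lactone (step 11).

Assumption: the SMILES is taken literally, i.e. 5R,6R,10R,13S, with the decalin antipodal to the sclareol series and the 6-OH cis to the C10 methyl.

**Step 1**
Reactants: 1 (S)-(+)-carvone
Product: 3 (5S)-2,6-dimethyl-5-(prop-1-en-2-yl)cyclohex-2-en-1-one (C6 epimer mixture; mainly trans), via lithium dienolate 2 (not isolated)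
Conditions: LiN(iPr)2, THF, −78 °C; MeI, −78 → 0 °C
Reagents that add atoms: iodomethane, CI
Why: Kinetic α'-deprotonation gives the cross-conjugated lithium dienolate, which is methylated by SN2 (enolate alkylation); the new C6 centre is flattened again in step 2, so its ratio is irrelevant.

**Step 2**
Reactants: 3 6-methylcarvone
Product: 5 (5R,6R)-2,6-dimethyl-6-(prop-2-en-1-yl)-5-(prop-1-en-2-yl)cyclohex-2-en-1-one (allyl trans to isopropenyl), via lithium dienolate 4 (not isolated)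
Conditions: LiN(iPr)2, THF–DMPU, −78 °C; allyl bromide, −78 → −20 °C
Reagents that add atoms: allyl bromide, C=CCBr
Why: Second kinetic enolate alkylation, in which allyl bromide attacks the face anti to the adjacent isopropenyl group, so the carvone stereocentre sets the quaternary carbon (future C10) with methyl cis and allyl trans to isopropenyl.

**Step 3**
Reactants: 5 allyl methyl carvone
Product: 7 (4aR,8aR)-7-chloro-2,5,5,8a-tetramethyl-4a,5,6,7,8,8a-hexahydronaphthalen-1(4H)-one (both C–Cl epimers), via tertiary chloride 6 (not isolated)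
Conditions: HCl (g), CH2Cl2, −30 °C; then TiCl4, −78 °C
Reagents that add atoms: hydrogen chloride, Cl
Why: Markovnikov HCl addition gives the tertiary chloride, TiCl4 ionises it, and the trans-disposed allyl terminus traps the cation 6-endo with chloride return to the secondary carbon (Lewis-acid cation–olefin cyclisation); ring A closes with the trans fusion already fixed by C5 and C10.

**Step 4**
Reactants: 7 chloro-octalone
Product: 8 (4aR,8aR)-2,5,5,8a-tetramethyl-4a,5,6,7,8,8a-hexahydronaphthalen-1(4H)-one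
Conditions: Bu3SnH, AIBN (cat.), PhMe, 110 °C
Reagents that add atoms: none
Why: Radical chain dehalogenation removes the secondary chloride without touching a stereocentre, so both C–Cl epimers converge.

**Step 5**
Reactants: 8 octalone
Product: 9 (4aR,8aR)-2,5,5,8a-tetramethyl-4a,5,6,7,8,8a-hexahydronaphthalene-1,4-dione
Conditions: CrO3, 3,5-dimethylpyrazole, CH2Cl2, −20 °C
Reagents that add atoms: chromium trioxide, O=[Cr](=O)=O
Why: Allylic oxidation of the γ-CH2 of the enone gives the ene-1,4-dione; the quaternary C10 blocks aromatisation and the non-basic medium keeps the now enolisable C5 from epimerising.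

**Step 6**
Reactants: 9 enedione
Product: 10 (4S,4aR,8aR)-4-hydroxy-2,5,5,8a-tetramethyl-4a,5,6,7,8,8a-hexahydronaphthalen-1(4H)-one
Conditions: NaBH4, CeCl3·7H2O, MeOH, −78 °C
Reagents that add atoms: none
Why: Luche 1,2-reduction of the less hindered C6 carbonyl (the C9 carbonyl sits between the quaternary carbon and the methyl-bearing alkene carbon); hydride enters anti to the axial C10 and C4 methyls, which places the new OH cis to the C10 methyl.

**Step 7**
Reactants: 10 hydroxy enone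
Product: 11 (4S,4aR,8aR)-2,5,5,8a-tetramethyl-4-[(triethylsilyl)oxy]-4a,5,6,7,8,8a-hexahydronaphthalen-1(4H)-one
Conditions: Et3SiOTf, 2,6-lutidine, CH2Cl2, −78 → 0 °C
Reagents that add atoms: triethylsilyl trifluoromethanesulfonate, CC[Si](CC)(CC)OS(=O)(=O)C(F)(F)F
Why: Silyl triflate silylation protects the hindered axial carbinol from the chromium oxidant of step 9 without touching a stereocentre.

**Step 8**
Reactants: 11 silyloxy enone
Product: 12 (1R,4S,4aR,8aR)-1-ethenyl-2,5,5,8a-tetramethyl-4-[(triethylsilyl)oxy]-1,4,4a,5,6,7,8,8a-octahydronaphthalen-1-ol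
Conditions: CH2=CHMgBr, CeCl3, THF, −78 → 0 °C; then H2O
Reagents that add atoms: vinylmagnesium bromide, C=C[Mg]Br
Why: Organocerium-type 1,2-addition to the hindered enone carbonyl, expected from the face anti to the C10 methyl; the new carbinol centre is erased in step 9, so its configuration does not matter.

**Step 9**
Reactants: 12 divinyl carbinol
Product: 15 (1R,4aR,8aR)-4-ethenyl-3,4a,8,8-tetramethyl-1-[(triethylsilyl)oxy]-4a,5,6,7,8,8a-hexahydronaphthalen-2(1H)-one, via chlorochromate ester 13 (not isolated), via rearranged chromate ester 14 (not isolated)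
Conditions: [C5H5NH][CrO3Cl] (pyridinium chlorochromate), NaOAc, 4 Å MS, CH2Cl2, 23 °C
Reagents that add atoms: pyridinium chlorochromate, [O-][Cr](=O)(=O)Cl.c1cc[nH+]cc1
Why: Babler–Dauben oxidative transposition, in which the tertiary chromate ester undergoes a [3,3]-sigmatropic shift through the ring allyl unit to form the C7–O bond and the tetrasubstituted C8=C9 alkene, and the secondary chromate then collapses to the ketone; C5, C6 and C10 are untouched.

**Step 10**
Reactants: 16 (S)-malic acid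
Product: 17 2-[(2S,4S)-2-tert-butyl-5-oxo-1,3-dioxolan-4-yl]acetic acid (cis)
Conditions: t-BuCHO, TsOH (cat.), H2SO4 (cat.), pentane, reflux, Dean–Stark; recrystallise
Reagents that add atoms: pivalaldehyde, CC(C)(C)C=O
Why: Acid-catalysed acetalisation of the α-hydroxy acid gives the cis-dioxolanone as the favoured, crystalline isomer, so the malic acid centre sets the acetal centre (self-regeneration of stereocentres).

**Step 11**
Reactants: 15 vinyl dienone; 17 dioxolanone acid
Product: 21 (1R,4aR,8aR)-1-hydroxy-4-{2-[(3S)-3-hydroxy-5-oxooxolan-3-yl]ethyl}-3,4a,8,8-tetramethyl-4a,5,6,7,8,8a-hexahydronaphthalen-2(1H)-one (target), via dilithium enolate 18 (not isolated), via Michael adduct 19 (not isolated), via seco acid 20 (not isolated)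
Conditions: 17, LiN(SiMe3)2 (2.1 equiv), THF, −78 °C; add 15, −78 → −20 °C; LiBH4 (3 equiv), −20 → 0 °C; then 1 M HCl, THF, 23 °C
Reagents that add atoms: none
Why: The planar dioxolanone enolate adds 1,6 to the unhindered vinyl terminus anti to the tert-butyl group (vinylogous Michael addition with retention, C13 = S), the resulting lithium dienolate masks the C7 ketone while LiBH4 reduces the dioxolanone carbonyl to CH2OH, and acid then reprotonates to the conjugated enone, closes the γ-lactone and removes the silyl ether.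

**Compound list**

1 | (S)-(+)-carvone, (5S)-2-methyl-5-(prop-1-en-2-yl)cyclohex-2-en-1-one | CC1=CC[C@@H](CC1=O)C(C)=C | starting material
2 | lithium cross-conjugated dienolate of 1 | C=C(C)[C@H]1CC=C(C)C([O-])=C1.[Li+] | intermediate
3 | (5S)-2,6-dimethyl-5-(prop-1-en-2-yl)cyclohex-2-en-1-one (C6 epimers, mainly 6R trans) | C=C(C)[C@H]1CC=C(C)C(=O)C1C | intermediate
4 | lithium dienolate of 3 | C=C(C)[C@H]1CC=C(C)C([O-])=C1C.[Li+] | intermediate
5 | (5R,6R)-2,6-dimethyl-6-(prop-2-en-1-yl)-5-(prop-1-en-2-yl)cyclohex-2-en-1-one | C=C(C)[C@H]1CC=C(C)C(=O)[C@]1(C)CC=C | intermediate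
6 | (5S,6R)-5-(2-chloropropan-2-yl)-2,6-dimethyl-6-(prop-2-en-1-yl)cyclohex-2-en-1-one | CC(C)(Cl)[C@H]1CC=C(C)C(=O)[C@]1(C)CC=C | intermediate
7 | (4aR,8aR)-7-chloro-2,5,5,8a-tetramethyl-4a,5,6,7,8,8a-hexahydronaphthalen-1(4H)-one (C7 epimers) | CC1=CC[C@@H]2C(C)(C)CC(Cl)C[C@@]2(C)C1=O | intermediate
8 | (4aR,8aR)-2,5,5,8a-tetramethyl-4a,5,6,7,8,8a-hexahydronaphthalen-1(4H)-one | CC1=CC[C@@H]2C(C)(C)CCC[C@@]2(C)C1=O | intermediate
9 | (4aR,8aR)-2,5,5,8a-tetramethyl-4a,5,6,7,8,8a-hexahydronaphthalene-1,4-dione | CC1=CC(=O)[C@@H]2C(C)(C)CCC[C@@]2(C)C1=O | intermediate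
10 | (4S,4aR,8aR)-4-hydroxy-2,5,5,8a-tetramethyl-4a,5,6,7,8,8a-hexahydronaphthalen-1(4H)-one | CC1=C[C@H](O)[C@@H]2C(C)(C)CCC[C@@]2(C)C1=O | intermediate
11 | (4S,4aR,8aR)-2,5,5,8a-tetramethyl-4-[(triethylsilyl)oxy]-4a,5,6,7,8,8a-hexahydronaphthalen-1(4H)-one | CC1=C[C@H](O[Si](CC)(CC)CC)[C@@H]2C(C)(C)CCC[C@@]2(C)C1=O | intermediate
12 | (1R,4S,4aR,8aR)-1-ethenyl-2,5,5,8a-tetramethyl-4-[(triethylsilyl)oxy]-1,4,4a,5,6,7,8,8a-octahydronaphthalen-1-ol | CC1=C[C@H](O[Si](CC)(CC)CC)[C@@H]2C(C)(C)CCC[C@@]2(C)[C@@]1(O)C=C | intermediate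
13 | tertiary chlorochromate ester of 12 | CC1=C[C@H](O[Si](CC)(CC)CC)[C@@H]2C(C)(C)CCC[C@@]2(C)[C@@]1(O[Cr](=O)(=O)Cl)C=C | intermediate
14 | rearranged secondary allylic chlorochromate ester (O on C7, C8=C9) | C=CC1=C(C)[C@H](O[Cr](=O)(=O)Cl)[C@H](O[Si](CC)(CC)CC)[C@@H]2C(C)(C)CCC[C@@]12C | intermediate
15 | (1R,4aR,8aR)-4-ethenyl-3,4a,8,8-tetramethyl-1-[(triethylsilyl)oxy]-4a,5,6,7,8,8a-hexahydronaphthalen-2(1H)-one | C=CC1=C(C)C(=O)[C@H](O[Si](CC)(CC)CC)[C@@H]2C(C)(C)CCC[C@@]12C | intermediate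
16 | (S)-malic acid | O[C@@H](CC(=O)O)C(=O)O | starting material
17 | 2-[(2S,4S)-2-tert-butyl-5-oxo-1,3-dioxolan-4-yl]acetic acid | CC(C)(C)[C@H]1O[C@@H](CC(=O)O)C(=O)O1 | intermediate
18 | dilithium enolate-carboxylate of 17 | CC(C)(C)[C@H]1OC(CC(=O)[O-])=C([O-])O1.[Li+].[Li+] | intermediate
19 | 1,6-Michael adduct as dilithium dienolate-carboxylate (C7 enolate, C9=C11) | CC1=C([O-])[C@H](O[Si](CC)(CC)CC)[C@@H]2C(C)(C)CCC[C@@]2(C)C1=CC[C@@]1(CC(=O)[O-])O[C@H](C(C)(C)C)OC1=O.[Li+].[Li+] | intermediate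
20 | (3S)-3-hydroxy-3-(hydroxymethyl)-5-[(4R,4aR,8aR)-2,5,5,8a-tetramethyl-3-oxo-4-(triethylsilyloxy)-3,4,4a,5,6,7,8,8a-octahydronaphthalen-1-yl]pentanoic acid | CC1=C(CC[C@@](O)(CO)CC(=O)O)[C@]2(C)CCCC(C)(C)[C@H]2[C@@H](O[Si](CC)(CC)CC)C1=O | intermediate
21 | (1R,4aR,8aR)-1-hydroxy-4-{2-[(3S)-3-hydroxy-5-oxooxolan-3-yl]ethyl}-3,4a,8,8-tetramethyl-4a,5,6,7,8,8a-hexahydronaphthalen-2(1H)-one | CC1=C(CC[C@@]2(O)COC(=O)C2)[C@]2(C)CCCC(C)(C)[C@H]2[C@@H](O)C1=O | target

**Totals**

Total step count: 11. Longest linear sequence: 10 (steps 1–9 and 11; step 10 makes the second fragment).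

**Steps most likely to fail**

Step 3 (ring A closure). The unactivated vinyl group is a weak cation trap, so elimination or hydride and methyl shifts of the secondary cation can compete. The fallback sets out from 3 and uses a silicon-directed terminator. Alkylation of 3 with 3-bromo-1-(trimethylsilyl)prop-1-yne (LiN(iPr)2, THF, −78 °C) gives (5R,6R)-2,6-dimethyl-5-(prop-1-en-2-yl)-6-[3-(trimethylsilyl)prop-2-yn-1-yl]cyclohex-2-en-1-one F1. Semihydrogenation (H2, Pd on CaCO3 poisoned with Pb(OAc)2, quinoline) gives the Z-vinylsilane (5R,6R)-2,6-dimethyl-5-(prop-1-en-2-yl)-6-[(2Z)-3-(trimethylsilyl)prop-2-en-1-yl]cyclohex-2-en-1-one F2. HCl then TiCl4 closes ring A at the silicon-bearing carbon through a β-silyl cation that loses the silyl group, giving (4aR,8aR)-2,5,5,8a-tetramethyl-4a,5,8,8a-tetrahydronaphthalen-1(4H)-one F3. H2 over RhCl(PPh3)3 saturates only the disubstituted ring A alkene, and the route is rejoined at 8.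

Step 9 (direction of the chromate shift). The chromate ester of 12 has two allylic termini and may migrate to the vinyl CH2, which would give a dienal. The fallback sets out from 11 and uses a C2 unit that offers only the ring terminus. Addition of HC≡CMgBr with CeCl3 gives (1R,4S,4aR,8aR)-1-ethynyl-2,5,5,8a-tetramethyl-4-[(triethylsilyl)oxy]-1,4,4a,5,6,7,8,8a-octahydronaphthalen-1-ol F4. The same chromate transposition then gives (1R,4aR,8aR)-4-ethynyl-3,4a,8,8-tetramethyl-1-[(triethylsilyl)oxy]-4a,5,6,7,8,8a-hexahydronaphthalen-2(1H)-one F5. Semihydrogenation of the alkyne (H2, Pd on CaCO3 poisoned with Pb(OAc)2, quinoline) rejoins the route at 15.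

Step 11 (one-pot union). The dianion may add sluggishly to the dienone, and the in-situ enolate protection of the C7 ketone during LiBH4 reduction may not hold. The fallback sets out from 15 and 17 and separates the events with a redox detour. The Michael addition alone, quenched with AcOH, gives the keto acid 2-{(2S,4S)-2-tert-butyl-5-oxo-4-[2-((4R,4aR,8aR)-2,5,5,8a-tetramethyl-3-oxo-4-(triethylsilyloxy)-3,4,4a,5,6,7,8,8a-octahydronaphthalen-1-yl)ethyl]-1,3-dioxolan-4-yl}acetic acid F6. NaBH4 in EtOH reduces both the ketone and the dioxolanone, and 1 M HCl closes the lactone and removes the silyl ether, giving the triol lactone (4S)-4-{2-[(4R,4aR,8aR)-3,4-dihydroxy-2,5,5,8a-tetramethyl-3,4,4a,5,6,7,8,8a-octahydronaphthalen-1-yl]ethyl}-4-hydroxyoxolan-2-one F7. MnO2 in CH2Cl2 re-oxidises only the allylic C7 carbinol, and the route is rejoined at 21.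

**Further compounds**

F1 | step 3 | (5R,6R)-2,6-dimethyl-5-(prop-1-en-2-yl)-6-[3-(trimethylsilyl)prop-2-yn-1-yl]cyclohex-2-en-1-one | C=C(C)[C@H]1CC=C(C)C(=O)[C@]1(C)CC#C[Si](C)(C)C
F2 | step 3 | (5R,6R)-2,6-dimethyl-5-(prop-1-en-2-yl)-6-[(2Z)-3-(trimethylsilyl)prop-2-en-1-yl]cyclohex-2-en-1-one | C=C(C)[C@H]1CC=C(C)C(=O)[C@]1(C)C/C=C\[Si](C)(C)C
F3 | step 3 | (4aR,8aR)-2,5,5,8a-tetramethyl-4a,5,8,8a-tetrahydronaphthalen-1(4H)-one | CC1=CC[C@@H]2C(C)(C)C=CC[C@@]2(C)C1=O
F4 | step 9 | (1R,4S,4aR,8aR)-1-ethynyl-2,5,5,8a-tetramethyl-4-[(triethylsilyl)oxy]-1,4,4a,5,6,7,8,8a-octahydronaphthalen-1-ol | CC1=C[C@H](O[Si](CC)(CC)CC)[C@@H]2C(C)(C)CCC[C@@]2(C)[C@@]1(O)C#C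
F5 | step 9 | (1R,4aR,8aR)-4-ethynyl-3,4a,8,8-tetramethyl-1-[(triethylsilyl)oxy]-4a,5,6,7,8,8a-hexahydronaphthalen-2(1H)-one | C#CC1=C(C)C(=O)[C@H](O[Si](CC)(CC)CC)[C@@H]2C(C)(C)CCC[C@@]12C
F6 | step 11 | 2-{(2S,4S)-2-tert-butyl-5-oxo-4-[2-((4R,4aR,8aR)-2,5,5,8a-tetramethyl-3-oxo-4-(triethylsilyloxy)-3,4,4a,5,6,7,8,8a-octahydronaphthalen-1-yl)ethyl]-1,3-dioxolan-4-yl}acetic acid | CC1=C(CC[C@@]2(CC(=O)O)O[C@H](C(C)(C)C)OC2=O)[C@]2(C)CCCC(C)(C)[C@H]2[C@@H](O[Si](CC)(CC)CC)C1=O
F7 | step 11 | (4S)-4-{2-[(4R,4aR,8aR)-3,4-dihydroxy-2,5,5,8a-tetramethyl-3,4,4a,5,6,7,8,8a-octahydronaphthalen-1-yl]ethyl}-4-hydroxyoxolan-2-one (C7 epimers) | CC1=C(CC[C@@]2(O)COC(=O)C2)[C@]2(C)CCCC(C)(C)[C@H]2[C@@H](O)C1O
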